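**Retrosynthetic overview**
- The target is a 2,3-seco-labdane ether (labdane numbering): cyclohexane ring B (C5–C10) is cis-fused to tetrahydropyran ring C (O–C8–C9–C11–C12–C13). The strategy rests on the C8–C9 fusion, where O8 and C11 are cis beside the quaternary C10 (CH3, CH2CO2H); this is the signature of trans delivery of C10 and O13 to the two faces of a Z C8=C9 alkene.
- C9–C10 and C8–O are disconnected together (rings B and C formed in one operation, B by C–C and C by C–O bonding) to the acyclic Z hydroxy dienyl alkylidene malonate 23. The malonate later becomes CH2CO2H by hydrolysis and decarboxylation.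
- 23 is cut at C7–C8 (Negishi coupling) into Z alkenyl iodide 5, made from (R)-linalool (C13 from the chiral pool; ozonolysis, iodo-Wittig), and alkyl bromide 20.
- 20 comes from 5,6-dihydro-2H-pyran-2-one: asymmetric rhodium-catalysed addition sets C5, double methylation builds C4, and the hindered alkylidene malonate is made by methylcupration/acylation of an ynoate, not by Knoevenagel condensation of the hindered, enolisable ketone.

Key step: step 13

Assumption: commercial (R)-(−)-linalool of high enantiomeric purity supplies C13 unchanged; atom labels C1–C20 are labdane numbers.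

**Route**

Step 1
Reactants: 1 (R)-linalool, (3R)-3,7-dimethylocta-1,6-dien-3-ol
Product: 2 triethyl{[(3R)-3,7-dimethylocta-1,6-dien-3-yl]oxy}silane
Conditions: Et3SiOTf, 2,6-lutidine, CH2Cl2, −78 → 0 °C
Reagents that add atoms: triethylsilyl trifluoromethanesulfonate, CC[Si](CC)(CC)OS(=O)(=O)C(F)(F)F
Why: Silyl ether formation with the triflate and a hindered pyridine base silylates even the tertiary alcohol, which must be masked because the free 4-hydroxy aldehyde of the next step would close to a lactol; C13 keeps the (R) configuration of the chiral pool.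

Step 2
Reactants: 2 triethyl{[(3R)-3,7-dimethylocta-1,6-dien-3-yl]oxy}silane
Product: 4 (4R)-4-methyl-4-(triethylsilyloxy)hex-5-enal, via ozonide 3 (not isolated)
Conditions: O3 (1 equiv, Sudan Red 7B end point), CH2Cl2, −78 °C; then PPh3, −78 °C → rt
Reagents that add atoms: ozone, [O-][O+]=O
Why: Ozonolysis with reductive work-up, metered to one equivalent, should cleave the electron-rich trisubstituted alkene well before the monosubstituted vinyl group next to the bulky silyloxy carbon, giving the aldehyde carbon that becomes C9.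

Step 3
Reactants: 4 (4R)-4-methyl-4-(triethylsilyloxy)hex-5-enal
Product: 5 (3R,6Z)-7-iodo-3-methyl-3-(triethylsilyloxy)octa-1,6-diene
Conditions: EtPPh3I, n-BuLi, THF, rt; I2, −78 °C; NaHMDS, −20 °C; then 4, −78 °C → rt
Reagents that add atoms: ethyltriphenylphosphonium iodide, CC[P+](c1ccccc1)(c1ccccc1)c1ccccc1.[I-]; iodine, II
Why: Stork–Zhao-type Wittig olefination with the alpha-iodo ylide is kinetically Z selective for aliphatic aldehydes, which should place iodine (the site of the later C7–C8 bond) cis to the C11 chain and the C17 methyl trans to it.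

Step 4
Reactants: 6 5,6-dihydro-2H-pyran-2-one; 7 4,4,5,5-tetramethyl-2-(prop-1-en-2-yl)-1,3,2-dioxaborolane
Product: 8 (4S)-4-(prop-1-en-2-yl)oxan-2-one
Conditions: [Rh(OH)((S)-BINAP)]2 (3 mol% Rh), dioxane/H2O (10:1), 60 °C
Reagents that add atoms: none
Why: Hayashi–Miyaura rhodium-catalysed asymmetric conjugate addition of an alkenylboronate to a cyclic enoate sets C5; with (S)-BINAP the alkenylrhodium should add to the face that gives the (S) centre, in line with the sense established for six-membered cyclic acceptors (the antipodal ligand is the remedy if the sense proves reversed).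

Step 5
Reactants: 8 (4S)-4-(prop-1-en-2-yl)oxan-2-one
Product: 10 methyl (3S)-5-[(tert-butyldimethylsilyl)oxy]-3-(prop-1-en-2-yl)pentanoate, via hydroxy ester 9 (not isolated)
Conditions: NaOMe (0.1 equiv), MeOH, 0 °C → rt; AcOH (0.1 equiv), concentrate cold; then TBSCl, imidazole, DMF, rt
Reagents that add atoms: methanol, CO; tert-butyldimethylsilyl chloride, CC(C)(C)[Si](C)(C)Cl
Why: Methoxide-catalysed transesterification opens the delta-lactone in methanol and silyl ether protection of the primary alcohol locks the open form, leaving C3 as the methyl ester and C7–O masked for the enolate and organocopper steps.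

Step 6
Reactants: 10 methyl (3S)-5-[(tert-butyldimethylsilyl)oxy]-3-(prop-1-en-2-yl)pentanoate
Product: 12 methyl (3R)-5-[(tert-butyldimethylsilyl)oxy]-2,2-dimethyl-3-(prop-1-en-2-yl)pentanoate, via monomethyl ester 11 (not isolated)
Conditions: LDA, THF, −78 °C; MeI; then LDA, −78 °C; MeI, DMPU, −78 → 0 °C
Reagents that add atoms: iodomethane, CI
Why: Two successive ester enolate alkylations with iodomethane create the quaternary C4; C5 is beta to the ester and is not deprotonated, and no stereocentre arises at C4 because both new groups are methyl (the descriptor at C5 changes only through priorities).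

Step 7
Reactants: 12 methyl (3R)-5-[(tert-butyldimethylsilyl)oxy]-2,2-dimethyl-3-(prop-1-en-2-yl)pentanoate
Product: 14 methyl (3S)-3-acetyl-5-[(tert-butyldimethylsilyl)oxy]-2,2-dimethylpentanoate, via ozonide 13 (not isolated)
Conditions: O3, CH2Cl2, −78 °C; then PPh3, −78 °C → rt
Reagents that add atoms: ozone, [O-][O+]=O
Why: Ozonolysis with reductive work-up of the only alkene, the 1,1-disubstituted isopropenyl group, gives the methyl ketone under neutral conditions that should not enolise the adjacent C5.

Step 8
Reactants: 14 methyl (3S)-3-acetyl-5-[(tert-butyldimethylsilyl)oxy]-2,2-dimethylpentanoate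
Product: 17 dimethyl (4R)-4-{2-[(tert-butyldimethylsilyl)oxy]ethyl}-5,5-dimethylhex-2-ynedioate, via enol phosphate 15 (not isolated), via lithium acetylide 16 (not isolated)
Conditions: LDA (1.1 equiv), THF, −78 °C; ClP(O)(OEt)2, −78 °C → rt; LDA (2.3 equiv), −78 °C → rt; then ClCO2Me, −78 → 0 °C
Reagents that add atoms: methyl chloroformate, COC(=O)Cl
Why: Kinetic enolisation at the methyl group, O-phosphorylation and base-induced elimination of the enol phosphate (the standard methyl ketone to alkyne conversion) give the lithium acetylide, which is C-acylated in the same flask by the chloroformate; the C3 ester has no alpha-hydrogen and the hindered C5–H is not removed at −78 °C.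

Step 9
Reactants: 17 dimethyl (4R)-4-{2-[(tert-butyldimethylsilyl)oxy]ethyl}-5,5-dimethylhex-2-ynedioate
Product: 19 dimethyl 2-[(3R)-5-[(tert-butyldimethylsilyl)oxy]-3-(1-methoxy-2-methyl-1-oxopropan-2-yl)pentan-2-ylidene]propanedioate, via alkenylcuprate 18 (not isolated)
Conditions: Me2CuLi (from MeLi and CuI), THF, −78 °C; then ClCO2Me, −78 → −30 °C
Reagents that add atoms: lithium dimethylcuprate, [Li+].C[Cu-]C; methyl chloroformate, COC(=O)Cl
Why: Syn carbocupration (Gilman reagent conjugate addition) of the sterically open alkynoate installs the C20 methyl on C10, and C-acylation of the resulting alpha-(methoxycarbonyl)alkenylcuprate by the chloroformate completes the tetrasubstituted alkylidene malonate at low temperature without base, so the C5–H gamma to the malonate is not epimerised.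

Step 10
Reactants: 19 dimethyl 2-[(3R)-5-[(tert-butyldimethylsilyl)oxy]-3-(1-methoxy-2-methyl-1-oxopropan-2-yl)pentan-2-ylidene]propanedioate
Product: 20 dimethyl 2-[(3R)-5-bromo-3-(1-methoxy-2-methyl-1-oxopropan-2-yl)pentan-2-ylidene]propanedioate
Conditions: Ph3PBr2, CH2Cl2, 0 °C → rt
Reagents that add atoms: triphenylphosphine dibromide, BrP(Br)(c1ccccc1)(c1ccccc1)c1ccccc1
Why: Triphenylphosphine dibromide converts a primary silyl ether directly into the bromide through the alkoxyphosphonium ion (Appel-type substitution), which avoids a free delta-hydroxy ester that would relactonise.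

Step 11
Reactants: 20 dimethyl 2-[(3R)-5-bromo-3-(1-methoxy-2-methyl-1-oxopropan-2-yl)pentan-2-ylidene]propanedioate; 5 (3R,6Z)-7-iodo-3-methyl-3-(triethylsilyloxy)octa-1,6-diene
Product: 22 dimethyl 2-[(3R,6Z,10R)-3-(1-methoxy-2-methyl-1-oxopropan-2-yl)-6,10-dimethyl-10-(triethylsilyloxy)dodeca-6,11-dien-2-ylidene]propanedioate, via alkylzinc bromide 21 (not isolated)
Conditions: Zn dust (BrCH2CH2Br/Me3SiCl-activated), LiCl, THF, 50 °C; then 5, PdCl2(dppf) (5 mol%), THF, rt → 45 °C
Reagents that add atoms: none
Why: LiCl-assisted zinc insertion gives a primary alkylzinc bromide that tolerates the esters and the alkylidene malonate, and palladium-catalysed Negishi coupling with the alkenyl iodide forms C7–C8 with retention of the Z geometry under neutral conditions.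

Step 12
Reactants: 22 dimethyl 2-[(3R,6Z,10R)-3-(1-methoxy-2-methyl-1-oxopropan-2-yl)-6,10-dimethyl-10-(triethylsilyloxy)dodeca-6,11-dien-2-ylidene]propanedioate
Product: 23 dimethyl 2-[(3R,6Z,10R)-10-hydroxy-3-(1-methoxy-2-methyl-1-oxopropan-2-yl)-6,10-dimethyldodeca-6,11-dien-2-ylidene]propanedioate
Conditions: HF·pyridine, pyridine, THF, 0 °C → rt
Reagents that add atoms: none
Why: Fluoride-mediated desilylation with pyridine-buffered HF·pyridine frees the tertiary alcohol without base, so the alkylidene malonate is not deconjugated and C5 is not scrambled.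

Step 13
Reactants: 23 dimethyl 2-[(3R,6Z,10R)-10-hydroxy-3-(1-methoxy-2-methyl-1-oxopropan-2-yl)-6,10-dimethyldodeca-6,11-dien-2-ylidene]propanedioate
Product: 24 dimethyl 2-[(2R,4aS,5S,6R,8aR)-2-ethenyl-6-(1-methoxy-2-methyl-1-oxopropan-2-yl)-2,5,8a-trimethyloctahydro-2H-chromen-5-yl]propanedioate
Conditions: Sc(OTf)3 (20 mol%), 2,6-di-tert-butyl-4-methylpyridine (25 mol%), CH2Cl2, −40 → 0 °C
Reagents that add atoms: none
Why: Proposed new method: two-point binding of Sc(OTf)3 to the malonate carbonyls polarises the C10=C1 bond so that C10 behaves as a masked tertiary cation; C9 of the Z trisubstituted alkene attacks C10 through a chair transition state, the C13 hydroxyl adds to the developing tertiary C8 cation, and the oxonium proton is passed (through the hindered pyridine) to the scandium malonate enolate, so the step is an isomerisation that turns the catalyst over. The closest known reaction types are Lewis-acid-promoted ene and cation–olefin cyclisations of aldehyde-derived alkylidene malonates and hydroxyl-terminated polyene cyclisations; a ketone-derived, beta,beta-disubstituted malonate creating a quaternary carbon in this way is not established. Ring B closes 6-exo with respect to the C10=C1 acceptor bond and 6-endo with respect to the C8=C9 alkene, and ring C closes 6-endo by O–C8 bonding. C10 is set by allylic 1,3-strain, which keeps H5 in the plane of the alkylidene malonate so that C9 bonds on the face carrying C6 and away from the C4 group (C4 equatorial, C20 axial); C9 is set by the chair with the Z alkene, which puts C11 axial and trans to C20; C8 is set by trans addition across the Z alkene, which delivers O13 cis to C11 and leaves H9 syn to the C8 methyl. The step needs C–C bond formation to outrun ionisation of the tertiary allylic alcohol and the chair to beat the boat; two six-membered rings, two tertiary cationic centres, the buffered catalytic low-temperature conditions and the C5 substituent are what should secure this.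

Step 14
Reactants: 24 dimethyl 2-[(2R,4aS,5S,6R,8aR)-2-ethenyl-6-(1-methoxy-2-methyl-1-oxopropan-2-yl)-2,5,8a-trimethyloctahydro-2H-chromen-5-yl]propanedioate
Product: 25 2-[(2R,4aS,5S,6R,8aR)-6-(2-carboxypropan-2-yl)-2-ethenyl-2,5,8a-trimethyloctahydro-2H-chromen-5-yl]propanedioic acid
Conditions: KOH (excess), ethylene glycol/H2O (5:1), 120 °C; then 1 M HCl, 0 °C, to pH 3
Reagents that add atoms: potassium hydroxide, [K+].[OH-]
Why: Saponification under forcing alkaline conditions cleaves the two malonate esters and the hindered alpha,alpha-dimethyl ester, the ether, the vinyl group and all five stereocentres being inert to hydroxide, and cold acidification to pH 3 spares the tertiary allylic ether.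

Step 15
Reactants: 25 2-[(2R,4aS,5S,6R,8aR)-6-(2-carboxypropan-2-yl)-2-ethenyl-2,5,8a-trimethyloctahydro-2H-chromen-5-yl]propanedioic acid
Product: 26 2-[(2R,4aS,5S,6R,8aR)-5-(carboxymethyl)-2-ethenyl-2,5,8a-trimethyloctahydro-2H-chromen-6-yl]-2-methylpropanoic acid (CNP0186744.1)
Conditions: pyridine, 110 °C
Reagents that add atoms: none
Why: Thermal decarboxylation of the substituted malonic acid through its cyclic six-membered transition state leaves CH2CO2H on C10 and touches no stereocentre.

**Compound list**
1 | (R)-linalool, (3R)-3,7-dimethylocta-1,6-dien-3-ol | C=C[C@@](O)(C)CCC=C(C)C | starting material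
2 | triethyl{[(3R)-3,7-dimethylocta-1,6-dien-3-yl]oxy}silane | C=C[C@@](O[Si](CC)(CC)CC)(C)CCC=C(C)C | intermediate
3 | 5,5-dimethyl-3-[(3R)-3-methyl-3-(triethylsilyloxy)pent-4-en-1-yl]-1,2,4-trioxolane (ozonide, ring carbon unassigned) | C=C[C@@](O[Si](CC)(CC)CC)(C)CCC1OC(C)(C)OO1 | intermediate (not isolated)
4 | (4R)-4-methyl-4-(triethylsilyloxy)hex-5-enal | C=C[C@@](O[Si](CC)(CC)CC)(C)CCC=O | intermediate
5 | (3R,6Z)-7-iodo-3-methyl-3-(triethylsilyloxy)octa-1,6-diene | C=C[C@@](O[Si](CC)(CC)CC)(C)CC/C=C(/C)I | intermediate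
6 | 5,6-dihydro-2H-pyran-2-one | O=C1C=CCCO1 | starting material
7 | 4,4,5,5-tetramethyl-2-(prop-1-en-2-yl)-1,3,2-dioxaborolane | CC(=C)B1OC(C)(C)C(C)(C)O1 | starting material
8 | (4S)-4-(prop-1-en-2-yl)oxan-2-one | CC(=C)[C@H]1CCOC(=O)C1 | intermediate
9 | methyl (3S)-5-hydroxy-3-(prop-1-en-2-yl)pentanoate | COC(=O)C[C@@H](C(C)=C)CCO | intermediate (not isolated)
10 | methyl (3S)-5-[(tert-butyldimethylsilyl)oxy]-3-(prop-1-en-2-yl)pentanoate | COC(=O)C[C@@H](C(C)=C)CCO[Si](C)(C)C(C)(C)C | intermediate
11 | methyl (3S)-5-[(tert-butyldimethylsilyl)oxy]-2-methyl-3-(prop-1-en-2-yl)pentanoate (both C2 epimers) | COC(=O)C(C)[C@@H](C(C)=C)CCO[Si](C)(C)C(C)(C)C | intermediate (not isolated)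
12 | methyl (3R)-5-[(tert-butyldimethylsilyl)oxy]-2,2-dimethyl-3-(prop-1-en-2-yl)pentanoate | COC(=O)C(C)(C)[C@@H](C(C)=C)CCO[Si](C)(C)C(C)(C)C | intermediate
13 | methyl (3S)-5-[(tert-butyldimethylsilyl)oxy]-2,2-dimethyl-3-(3-methyl-1,2,4-trioxolan-3-yl)pentanoate (ozonide, ring carbon unassigned) | COC(=O)C(C)(C)[C@@H](C1(C)OCOO1)CCO[Si](C)(C)C(C)(C)C | intermediate (not isolated)
14 | methyl (3S)-3-acetyl-5-[(tert-butyldimethylsilyl)oxy]-2,2-dimethylpentanoate | COC(=O)C(C)(C)[C@@H](C(C)=O)CCO[Si](C)(C)C(C)(C)C | intermediate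
15 | methyl (3S)-5-[(tert-butyldimethylsilyl)oxy]-3-{1-[(diethoxyphosphoryl)oxy]ethenyl}-2,2-dimethylpentanoate | COC(=O)C(C)(C)[C@@H](C(=C)OP(=O)(OCC)OCC)CCO[Si](C)(C)C(C)(C)C | intermediate (not isolated)
16 | lithium acetylide of methyl (3R)-5-[(tert-butyldimethylsilyl)oxy]-3-ethynyl-2,2-dimethylpentanoate | COC(=O)C(C)(C)[C@@H](C#C[Li])CCO[Si](C)(C)C(C)(C)C | intermediate (not isolated)
17 | dimethyl (4R)-4-{2-[(tert-butyldimethylsilyl)oxy]ethyl}-5,5-dimethylhex-2-ynedioate | COC(=O)C(C)(C)[C@@H](C#CC(=O)OC)CCO[Si](C)(C)C(C)(C)C | intermediate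
18 | lithium methyl(alkenyl)cuprate from syn addition of the Gilman reagent to 17 (copper on C1, cis to the new C20 methyl) | COC(=O)C(C)(C)[C@@H](/C(C)=C(\C(=O)OC)[Cu-]C)CCO[Si](C)(C)C(C)(C)C.[Li+] | intermediate (not isolated)
19 | dimethyl 2-[(3R)-5-[(tert-butyldimethylsilyl)oxy]-3-(1-methoxy-2-methyl-1-oxopropan-2-yl)pentan-2-ylidene]propanedioate | COC(=O)C(C)(C)[C@@H](C(C)=C(C(=O)OC)C(=O)OC)CCO[Si](C)(C)C(C)(C)C | intermediate
20 | dimethyl 2-[(3R)-5-bromo-3-(1-methoxy-2-methyl-1-oxopropan-2-yl)pentan-2-ylidene]propanedioate | COC(=O)C(C)(C)[C@@H](C(C)=C(C(=O)OC)C(=O)OC)CCBr | intermediate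
21 | alkylzinc bromide of 20 (C7–ZnBr, LiCl complex) | COC(=O)C(C)(C)[C@@H](C(C)=C(C(=O)OC)C(=O)OC)CC[Zn]Br | intermediate (not isolated)
22 | dimethyl 2-[(3R,6Z,10R)-3-(1-methoxy-2-methyl-1-oxopropan-2-yl)-6,10-dimethyl-10-(triethylsilyloxy)dodeca-6,11-dien-2-ylidene]propanedioate | C=C[C@@](O[Si](CC)(CC)CC)(C)CC/C=C(/C)CC[C@@H](C(C)(C)C(=O)OC)C(C)=C(C(=O)OC)C(=O)OC | intermediate
23 | dimethyl 2-[(3R,6Z,10R)-10-hydroxy-3-(1-methoxy-2-methyl-1-oxopropan-2-yl)-6,10-dimethyldodeca-6,11-dien-2-ylidene]propanedioate (key-step precursor) | C=C[C@@](O)(C)CC/C=C(/C)CC[C@@H](C(C)(C)C(=O)OC)C(C)=C(C(=O)OC)C(=O)OC | intermediate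
24 | dimethyl 2-[(2R,4aS,5S,6R,8aR)-2-ethenyl-6-(1-methoxy-2-methyl-1-oxopropan-2-yl)-2,5,8a-trimethyloctahydro-2H-chromen-5-yl]propanedioate (key-step product) | C=C[C@@]1(C)CC[C@H]2[C@@](C)(C(C(=O)OC)C(=O)OC)[C@H](C(C)(C)C(=O)OC)CC[C@@]2(C)O1 | intermediate
25 | 2-[(2R,4aS,5S,6R,8aR)-6-(2-carboxypropan-2-yl)-2-ethenyl-2,5,8a-trimethyloctahydro-2H-chromen-5-yl]propanedioic acid | C=C[C@@]1(C)CC[C@H]2[C@@](C)(C(C(=O)O)C(=O)O)[C@H](C(C)(C)C(=O)O)CC[C@@]2(C)O1 | intermediate
26 | 2-[(2R,4aS,5S,6R,8aR)-5-(carboxymethyl)-2-ethenyl-2,5,8a-trimethyloctahydro-2H-chromen-6-yl]-2-methylpropanoic acid | C=C[C@@]1(C)CC[C@H]2[C@@](C)(CC(=O)O)[C@H](C(C)(C)C(=O)O)CC[C@@]2(C)O1 | target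

**Step count**
Total: 15 steps. Longest linear sequence: 12 steps (steps 4–15, from 5,6-dihydro-2H-pyran-2-one); the linalool branch (steps 1–3) joins at step 11.

**Steps most likely to fail**

Step 13 (proposed new method). The tetrasubstituted acceptor may be activated too weakly, so that ionisation of the tertiary allylic alcohol or proton loss to ene-type alkenes outruns the bicyclisation; leakage through a boat transition state would erode the C9/C8 relationship. The fallback makes the two bonds in the opposite order by known chemistry, ring C first by a polar step and ring B second by a radical step. From 23, N-(phenylseleno)phthalimide with catalytic camphorsulfonic acid in CH2Cl2 at 0 °C should effect 6-endo (Markovnikov) selenoetherification by trans addition across the Z alkene. This gives dimethyl 2-{(3R)-5-[(2R,3R,6R)-6-ethenyl-2,6-dimethyl-3-(phenylselanyl)oxan-2-yl]-3-(1-methoxy-2-methyl-1-oxopropan-2-yl)pentan-2-ylidene}propanedioate F1; its C8,C9-inverted diastereomer would have to be separated, because C13 offers little facial control. Bu3SnH/AIBN (slow addition, benzene, 80 °C) then generates the secondary C9 radical, which closes ring B by 6-exo Giese-type addition to C10 of the alkylidene malonate. Hydrogen transfer to the malonyl radical returns the route at 24.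

Step 9. C-acylation of the hindered alkenylcuprate may lose to protonation (simple enoate) or O-acylation. The fallback builds the alkylidene malonate by carbonyl condensation: from ketone 14, TiCl4/pyridine-mediated Knoevenagel condensation with dimethyl malonate (THF, 0 °C → rt) leads directly to 19, bypassing steps 8 and 9. No compound outside the list is made (F0). The price is a slow condensation at a hindered ketone and the need to check C5 integrity.

Step 3. The iodo-ylide olefination may suffer erosion of Z selectivity, loss of iodine and low conversion. The fallback replaces ylide chemistry by stepwise cross-coupling. From aldehyde 4, Corey–Fuchs dibromo-olefination (CBr4, PPh3, Et3N, CH2Cl2, 0 °C) gives (3R)-7,7-dibromo-3-methyl-3-(triethylsilyloxy)hepta-1,6-diene F2. Palladium-catalysed trans-selective monomethylation (Me2Zn, PdCl2(DPEphos), THF) replaces the bromine trans to the chain and gives (3R,6Z)-7-bromo-3-methyl-3-(triethylsilyloxy)octa-1,6-diene F3. F3 takes the place of iodide 5 in the Negishi coupling of step 11 (Pd(P(t-Bu)3)2 as catalyst) and the route is rejoined at 22.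

Further compounds
F1 | step 13 | dimethyl 2-{(3R)-5-[(2R,3R,6R)-6-ethenyl-2,6-dimethyl-3-(phenylselanyl)oxan-2-yl]-3-(1-methoxy-2-methyl-1-oxopropan-2-yl)pentan-2-ylidene}propanedioate | C=C[C@@]1(C)CC[C@@H]([Se]c2ccccc2)[C@@](C)(CC[C@@H](C(C)(C)C(=O)OC)C(C)=C(C(=O)OC)C(=O)OC)O1
F0 | step 9 | none | none
F2 | step 3 | (3R)-7,7-dibromo-3-methyl-3-(triethylsilyloxy)hepta-1,6-diene | C=C[C@@](O[Si](CC)(CC)CC)(C)CCC=C(Br)Br
F3 | step 3 | (3R,6Z)-7-bromo-3-methyl-3-(triethylsilyloxy)octa-1,6-diene | C=C[C@@](O[Si](CC)(CC)CC)(C)CC/C=C(/C)Br
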